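Read the earlier runs from their late end. At 3.00 d in larch and 2.50 d in ash, free monomer reads 0.4 % and 0.4 % of the charge and monomer in chains 95.5 % and 97.4 %. So 0.0172 M and 0.0145 M stand in neither, on average 0.0159 M, close to the c(protic impurity) of 0.0150 M.

common to all: initiator 10 mol%
- larch: free monomer 0.42 M; transfer agent 0.090 M; protic impurity 0.015 M; run made earlier
- ash: free monomer 0.66 M; transfer agent 0.090 M; protic impurity 0.015 M; run made earlier
- flask: free monomer 0.30 M; transfer agent 0.0900 M; protic impurity 0.0150 M; time 4.0 d

| run | time / d | monomer in chains / % | free monomer / % |
|---|---|---|---|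
| larch | 1.04 | 83.0 | 12.8 |
| larch | 2.08 | 93.8 | 2.5 |
| larch | 3.00 | 95.5 | 0.4 |
| larch | 4.00 | 96.6 | 0.4 |
| ash | 0.500 | 77.7 | 19.3 |
| ash | 1.25 | 95.0 | 2.5 |
| ash | 2.50 | 97.4 | 0.4 |
| ash | 4.00 | 97.4 | 0.7 |

(standard deviation of a reading: 0.3 percentage points)

1. average number of monomer units in a chain (chains begun, living or dead) at 4.0 d
2. part of the free monomer that has reacted at 4.0 d

- the average divides the monomer in chains by the number of chains begun, living and dead together
- the earlier runs do not show the number of chains; that part of a forecast is a guess

Now run the flask in slow motion, as my own reckoning. In the first instants I let the protic impurity take its 0.0150 M of the 0.30 M free monomer, since ash already shows a gap of 0.0198 M at its first reading. In the middle, chains grow: between the first two readings free monomer halves every 0.441 d in larch and every 0.254 d in ash, so the halving time read in ash is shorter than in larch. This flask should run slower, but 4.0 d is long against those times, so at the end I put the remaining monomer in chains.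

Then the number of chains matters. The runs do not show it, so this is a guess: each chain begun costs one initiator, and transfer agent ends chains without beginning new ones. Initiator then counts the chains, and its charge allows 0.0300 M of them. Dividing c(free monomer) minus c(protic impurity) by that charge gives 9.50; call this the monomer per initiator.

The forecast says dp 2.3 and c 97.2 %, with “Chains begun, a guess, are about 0.09 + 0.03 ≈ 0.12 M”. My count differs from it by leaving out c(transfer agent).

The flask gives dp 9.54 and c 98.6 %.

    free monomer + initiator → spent initiator (k = 1.95 × 10⁻⁵ L mol⁻¹ s⁻¹)
    free monomer + initiator → living end + monomer in chains (k = 8.84 × 10⁻⁴ L mol⁻¹ s⁻¹)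
    living end + transfer agent → dead chain (kL = 2.68 × 10⁻⁵ L mol⁻¹ s⁻¹)
    protic impurity + free monomer → quenched substrate (k = 0.00103 L mol⁻¹ s⁻¹)
    free monomer + living end → monomer in chains + living end, rate k5*[living end]*[free monomer] (k = 5.86 × 10⁻⁴ L mol⁻¹ s⁻¹)

In this flask, half of the chain-starting turnover up to 4.0 d is done after 0.747 h, much earlier than half of the growth, which takes 0.522 d. At 4.00 d, living end and dead chain together stand at 0.0294 M and spent initiator at 6.475 × 10⁻⁴ M, against the 0.0300 M of initiator charged, and the monomer per initiator of 9.50 stands beside the computed dp of 9.54.

Read the same flask at 40 h: 10.9 % of the free monomer remains, so the monomer per initiator, less that remainder divided by the initiator charged, gives 8.41, and the computed dp is 8.58.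

The numbers in the tables stem from a simulated flask from invented constants; scatter was added.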